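**Plan** (numbering: chain C4 ester carbinol, C5, C6, C7 tertiary carbinol, C8 CHBr, C9, C10; ring C11 quaternary, C12 bearing benzylic C13, C14(Me)=C15, C16, C17 CHBr)
Cuts: O–C4 ester (macrolactone), C8–Br (epoxide opening), C4–isopropenyl and C5–C6 (ketone synthesis, Claisen), C13–aryl (Suzuki), C12=C13 and C14=C15 (methylenation, dehydrogenation), C10–C11 with C17–Br (1,2-shift), C10–C12 (carbonyl addition).
Feature used: in the six-membered ring C11–C12–C14–C15–C16–C17, C11 is quaternary between C17–Br and C12 with its C10 chain trans to bromine, the imprint of an anti 1,2-shift from a C12 carbinol onto a C11=C17 bromonium ion.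
Forward order: the carbocycle is bought as an enone; the C10–C8 chain is added at C12 and shifted to C11; the arene is coupled at C13; the chain is grown from C8 to C4; the 15-membered lactone is closed last; then bromohydrin and phenol are released.
Stereochemistry: C14 from SAMP alkylation (a relay that is later erased) steers C12; C11 and C17 follow from the stereospecific shift; C12–H from hydroboration anti to the C11 methyl; C4 from CBS reduction; C7/C8 from Shi epoxidation and SN2 opening.

Key step: step 6

Remark: the chain oxygen is carried as a triisopropylsilyl ether, whose hindered oxygen should not intercept the bromonium ion of the key step; the migrating group and the bonds formed are unchanged.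
Abbreviation in names: Q = (1S,2R,6S)-6-bromo-2-{[5-(methoxycarbonyl)-2-(methoxymethoxy)phenyl]methyl}-1,3-dimethylcyclohex-3-en-1-yl (ring–arene unit bonded through C11).

Step 1
Reactants: 1 3-iodopropan-1-ol
Product: 2 (3-iodopropoxy)triisopropylsilane
Conditions: i-Pr3SiCl, imidazole, CH2Cl2, 0 °C to rt
Reagents that add atoms: triisopropylsilyl chloride, CC(C)[Si](Cl)(C(C)C)C(C)C
Why: Imidazole-promoted silylation of a primary alcohol (silyl ether formation) is routine and leaves the iodide untouched, with no stereocentre involved.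

Step 2
Reactants: 3 2-methylcyclohex-2-en-1-one
Product: 4 (S)-2-(methoxymethyl)-N-(2-methylcyclohex-2-en-1-ylidene)pyrrolidin-1-amine
Conditions: SAMP, TsOH (cat.), cyclohexane, reflux, water separator
Reagents that add atoms: (S)-1-amino-2-(methoxymethyl)pyrrolidine (SAMP), COC[C@@H]1CCCN1N
Why: Acid-catalysed hydrazone formation is driven by azeotropic removal of water and should place the amino nitrogen anti to the methyl-bearing C2 to avoid allylic strain, with no carbon stereocentre formed.

Step 3
Reactants: 4 (S)-2-(methoxymethyl)-N-(2-methylcyclohex-2-en-1-ylidene)pyrrolidin-1-amine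
Product: 6 (S)-2-(methoxymethyl)-N-[(6R)-2,6-dimethylcyclohex-2-en-1-ylidene]pyrrolidin-1-amine, via lithium aza-enolate 5 (not isolated)
Conditions: LiN(i-Pr)2, THF, 0 °C; then MeI, −95 °C to rt
Reagents that add atoms: iodomethane, CI
Why: Kinetic deprotonation at the only sp3 α-carbon gives aza-enolate 5, and SAMP-hydrazone alkylation (Enders) delivers the methyl group to the face left open by the methoxymethylpyrrolidine, which should set the future C14 centre as R in the same sense as for cyclohexanone SAMP hydrazones.

Step 4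
Reactants: 6 (S)-2-(methoxymethyl)-N-[(6R)-2,6-dimethylcyclohex-2-en-1-ylidene]pyrrolidin-1-amine
Product: 7 (R)-2,6-dimethylcyclohex-2-en-1-one
Conditions: sat. aq. oxalic acid, Et2O, rt
Reagents that add atoms: water, O
Why: Two-phase hydrazone hydrolysis with oxalic acid frees the ketone without ozone, so the ring alkene survives, and is mild enough that the α-stereocentre should not epimerise.

Step 5
Reactants: 2 (3-iodopropoxy)triisopropylsilane and 7 (R)-2,6-dimethylcyclohex-2-en-1-one
Product: 10 (1R,6R)-2,6-dimethyl-1-[3-(triisopropylsilyloxy)propyl]cyclohex-2-en-1-ol, via alkyllithium 8 (not isolated), via organocerium reagent 9 (not isolated)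
Conditions: 2, t-BuLi, Et2O, −78 °C; CeCl3, THF, −78 °C; then 7, −78 °C
Reagents that add atoms: none
Why: Iodine–lithium exchange and transmetallation to cerium give a weakly basic, oxophilic reagent (organocerium 1,2-addition) that should add to the enone carbonyl without enolisation or conjugate addition, approaching anti to the adjacent C6 methyl group (1,2-induction) so that the carbinol centre (future C12) is R with the chain trans to that methyl.

Step 6
Reactants: 10 (1R,6R)-2,6-dimethyl-1-[3-(triisopropylsilyloxy)propyl]cyclohex-2-en-1-ol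
Product: 12 (2S,3S,6R)-3-bromo-2,6-dimethyl-2-[3-(triisopropylsilyloxy)propyl]cyclohexan-1-one, via bromonium ion 11 (not isolated)
Conditions: NBS, (CF3)2CHOH/CH2Cl2, −20 to 0 °C, dark
Reagents that add atoms: N-bromosuccinimide, O=C1CCC(=O)N1Br
Why: NBS should transfer Br+ to the C11=C17 alkene on the face opposite the pseudoaxial C10 chain, giving bromonium ion 11 with its positive charge on the methyl-bearing C11, and the C12–C10 bond, antiperiplanar to the breaking C11–Br bond, then shifts suprafacially to C11 while the hydroxyl oxygen collapses to the C12 ketone and its proton passes to succinimide anion. The closest known reaction type is the halonium-induced semipinacol rearrangement of tertiary allylic alcohols to β-halo ketones. No ring is closed, so no mode of ring closure applies; the two skeletal bonds C17–Br and C10–C11 are made in one event. Both new stereocentres are dictated by the C12 carbinol centre of 10: the chain keeps its face on migration, which gives C11 as S, and bromine is necessarily anti to it, which gives C17 as S. The step needs alkyl shift rather than bromo-epoxide formation, ring contraction or capture by the chain oxygen: only the conformer with the chain pseudoaxial can rearrange and it exposes the face anti to the chain, the ring bond C12–C14 lies near the alkene plane and cannot align, the strongly hydrogen-bonding non-basic solvent lowers the nucleophilicity of the hydroxyl oxygen, and the hindered silyl ether oxygen is a poor nucleophile. The β-bromo ketone 12 cannot lose HBr toward the carbonyl because C11 carries no hydrogen.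

Step 7
Reactants: 12 (2S,3S,6R)-3-bromo-2,6-dimethyl-2-[3-(triisopropylsilyloxy)propyl]cyclohexan-1-one
Product: 14 (5S,6S)-5-bromo-2,6-dimethyl-6-[3-(triisopropylsilyloxy)propyl]cyclohex-2-en-1-one, via silyl enol ether 13 (not isolated)
Conditions: Me3SiOTf, Et3N, CH2Cl2, 0 °C to rt; then Pd(OAc)2, MeCN, rt
Reagents that add atoms: none
Why: Soft enolisation can occur only toward C14 and gives silyl enol ether 13, which divalent palladium should palladate at C14 before β-hydride elimination toward the ring C15–H (Saegusa–Ito oxidation) gives the 2-methyl enone, erasing the C14 relay centre without strong base.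

Step 8
Reactants: 14 (5S,6S)-5-bromo-2,6-dimethyl-6-[3-(triisopropylsilyloxy)propyl]cyclohex-2-en-1-one
Product: 15 {3-[(1S,6S)-6-bromo-1,3-dimethyl-2-methylidenecyclohex-3-en-1-yl]propoxy}triisopropylsilane
Conditions: Cp2Ti(μ-CH2)(μ-Cl)AlMe2, pyridine, THF/toluene, −40 °C to rt
Reagents that add atoms: Cp2Ti(μ-CH2)(μ-Cl)AlMe2, C[Al-]1(C)C[Ti](C2C=CC=C2)(C2C=CC=C2)[Cl+]1
Why: The non-basic titanium methylidene (Tebbe methylenation) olefinates hindered, enolisable ketones by [2+2] addition and cycloreversion, so the γ-hydrogens at C16, whose removal would expel the C17 bromide, are not touched and no stereocentre is formed.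

Step 9
Reactants: 16 methyl 4-hydroxy-3-iodobenzoate
Product: 17 methyl 3-iodo-4-(methoxymethoxy)benzoate
Conditions: MeOCH2Cl, i-Pr2NEt, CH2Cl2, 0 °C to rt
Reagents that add atoms: chloromethyl methyl ether, COCCl
Why: O-Alkylation of the phenol (methoxymethyl ether formation) is routine and gives an acetal that is stable to the basic, organometallic and oxidative steps that follow.

Step 10
Reactants: 15 {3-[(1S,6S)-6-bromo-1,3-dimethyl-2-methylidenecyclohex-3-en-1-yl]propoxy}triisopropylsilane and 17 methyl 3-iodo-4-(methoxymethoxy)benzoate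
Product: 19 triisopropyl(3-Q-propoxy)silane, via alkylborane 18 (not isolated)
Conditions: 9-BBN, THF, rt to 50 °C; then 17, Pd(dppf)Cl2, AsPh3, Cs2CO3, DMF/H2O, rt to 50 °C
Reagents that add atoms: none
Why: 9-BBN should add boron to the exocyclic terminus C13 of the s-trans diene (anti-Markovnikov hydroboration) and hydrogen to C12 anti to the pseudoaxial C11 methyl group in the half-chair that keeps bromine and the C10 chain pseudoequatorial, setting C12 as R, after which the primary alkylborane 18 couples with aryl iodide 17 under zerovalent palladium catalysis (B-alkyl Suzuki–Miyaura coupling) without touching the secondary bromide or the ester.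

Step 11
Reactants: 19 triisopropyl(3-Q-propoxy)silane
Product: 20 3-Q-propan-1-ol
Conditions: Bu4NF, THF, 0 °C to rt
Reagents that add atoms: none
Why: Fluoride cleaves the primary silyl ether through the strong Si–F bond (desilylation) while the methyl ester, the acetal and the alkyl bromide should stay intact.

Step 12
Reactants: 20 3-Q-propan-1-ol
Product: 21 3-Q-propanal
Conditions: Dess–Martin periodinane, CH2Cl2, 0 °C to rt
Reagents that add atoms: none
Why: Dess–Martin oxidation converts the primary alcohol to the aldehyde under near-neutral conditions without over-oxidation and with no epimerisable centre nearby.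

Step 13
Reactants: 21 3-Q-propanal
Product: 23 2-methyl-5-Q-pent-1-en-3-yl acetate (both C8 epimers), via magnesium alkoxide 22 (not isolated)
Conditions: isopropenylmagnesium bromide, THF, −78 °C; then Ac2O, −78 °C to rt
Reagents that add atoms: isopropenylmagnesium bromide, C=C(C)[Mg]Br; acetic anhydride, CC(=O)OC(C)=O
Why: Grignard 1,2-addition to the aldehyde is far faster at low temperature than attack on the electron-rich aryl ester, alkoxide 22 is acetylated in the same flask, and the C8 carbinol centre may form as both epimers because it becomes sp2 in the next step.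

Step 14
Reactants: 23 2-methyl-5-Q-pent-1-en-3-yl acetate
Product: 26 (4E)-4-methyl-7-Q-hept-4-enoic acid, via silyl ketene acetal 24 (not isolated), via silyl ester 25 (not isolated)
Conditions: LiN(i-Pr)2, Me3SiCl, Et3N, THF, −78 to 50 °C; then aq. NH4Cl
Reagents that add atoms: none
Why: Enolisation with in situ silylation gives ketene acetal 24, which should rearrange (Ireland–Claisen rearrangement) through a chair transition state with the C9 chain equatorial to form the C5–C6 bond and the (E)-C7=C8 alkene, and hydrolysis of silyl ester 25 on work-up gives an acid that is chemically distinct from the aryl methyl ester.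

Step 15
Reactants: 26 (4E)-4-methyl-7-Q-hept-4-enoic acid
Product: 27 (4E)-N-methoxy-N,4-dimethyl-7-Q-hept-4-enamide
Conditions: MeNH(OMe)·HCl, EDC·HCl, N-methylmorpholine, CH2Cl2, 0 °C to rt
Reagents that add atoms: N,O-dimethylhydroxylamine hydrochloride, CNOC.Cl
Why: Carbodiimide-mediated amide coupling (Weinreb amide formation) engages only the free carboxylic acid and leaves the aryl methyl ester and all stereocentres untouched.

Step 16
Reactants: 27 (4E)-N-methoxy-N,4-dimethyl-7-Q-hept-4-enamide
Product: 28 (6E)-2,6-dimethyl-9-Q-nona-1,6-dien-3-one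
Conditions: isopropenylmagnesium bromide, THF, −40 to −10 °C; then cold aq. NH4Cl
Reagents that add atoms: isopropenylmagnesium bromide, C=C(C)[Mg]Br
Why: The Grignard reagent acylates only once on the N-methoxy-N-methyl amide (Weinreb ketone synthesis), which at low temperature is far more electrophilic than the electron-rich aryl methyl ester, so the isopropenyl ketone should be the only product.

Step 17
Reactants: 28 (6E)-2,6-dimethyl-9-Q-nona-1,6-dien-3-one
Product: 29 (3S,6E)-2,6-dimethyl-9-Q-nona-1,6-dien-3-ol
Conditions: (R)-2-methyl-CBS-oxazaborolidine (cat.), catecholborane, toluene, −78 °C; then aq. NaHCO3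
Reagents that add atoms: none
Why: Corey–Bakshi–Shibata reduction with the (R)-oxazaborolidine should treat the α-branched isopropenyl group as the large substituent and deliver hydride to the face that gives the (4S)-allylic alcohol, while catecholborane at low temperature leaves the ester and the alkenes alone.

Step 18
Reactants: 29 (3S,6E)-2,6-dimethyl-9-Q-nona-1,6-dien-3-ol
Product: 30 (3S)-2-methyl-5-[(2S,3S)-2-methyl-3-(2-Q-ethyl)oxiran-2-yl]pent-1-en-3-ol
Conditions: 1,2:4,5-di-O-isopropylidene-β-L-erythro-2,3-hexodiulo-2,6-pyranose (enantiomer of the D-fructose-derived Shi ketone), KHSO5 (as 2KHSO5·KHSO4·K2SO4), K2CO3, Bu4NHSO4, MeCN/CH2(OMe)2/aq. buffer pH 10.5, 0 °C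
Reagents that add atoms: potassium peroxymonosulfate, [K+].[O-]S(=O)(=O)OO
Why: The chiral dioxirane epoxidises trans-trisubstituted alkenes through a spiro transition state (Shi asymmetric epoxidation), so the unhindered C7=C8 alkene should react in preference to the hindered ring alkene and the 1,1-disubstituted isopropenyl group, and the L-series ketone is chosen because the D-series gives the (R,R) sense on such alkenes whereas (7S,8S) is needed.

Step 19
Reactants: 30 (3S)-2-methyl-5-[(2S,3S)-2-methyl-3-(2-Q-ethyl)oxiran-2-yl]pent-1-en-3-ol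
Product: 31 the benzoic acid corresponding to methyl ester 30
Conditions: LiOH, THF/MeOH/H2O, rt; then aq. NaH2PO4, 0 °C
Reagents that add atoms: lithium hydroxide, [Li+].[OH-]
Why: Saponification of the methyl benzoate (acyl–oxygen ester hydrolysis) should spare the trisubstituted epoxide and the hindered secondary bromide, and the buffered acidification avoids acid-triggered attack of the C4 hydroxyl on the epoxide.

Step 20
Reactants: 31 the benzoic acid corresponding to methyl ester 30
Product: 33 15-membered lactone between the arene carboxyl and O–C4 carrying the (7S,8S)-epoxide and the phenol methoxymethyl ether, via mixed anhydride 32 (not isolated)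
Conditions: 2-methyl-6-nitrobenzoic anhydride, DMAP, CH2Cl2, rt, slow addition at high dilution
Reagents that add atoms: none
Why: Mixed anhydride 32 should be attacked by the C4 hydroxyl at the less hindered substrate carbonyl under nucleophilic catalysis (Shiina macrolactonisation), closing the ring at room temperature with retention at C4 and without acid that could open the epoxide.

Step 21
Reactants: 33 15-membered epoxy lactone
Product: 34 15-membered lactone with (7S)-tertiary alcohol and (8R)-bromide, phenol as methoxymethyl ether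
Conditions: Li2NiBr4 (from LiBr and NiBr2), THF, 0 °C to rt; then H2O
Reagents that add atoms: dilithium tetrabromonickelate, [Li+].[Li+].[Ni+2].[Br-].[Br-].[Br-].[Br-]
Why: The soft bromide of Li2NiBr4 should open the epoxide by SN2 attack at the less substituted C8 with inversion (regioselective epoxide opening to a bromohydrin), turning the (8S)-epoxide carbon into the (8R)-bromide and releasing the (7S)-tertiary alcohol, while the acylated C4 oxygen can no longer act as an internal nucleophile.

Step 22
Reactants: 34 bromohydrin lactone methoxymethyl ether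
Product: 35 CNP0213075.1
Conditions: ZnBr2, n-PrSH, CH2Cl2, 0 °C
Reagents that add atoms: none
Why: ZnBr2 activates the aryl methoxymethyl ether and the thiol captures the oxocarbenium fragment (Lewis acid–thiol acetal cleavage), a fast and weakly acidic deprotection that should spare the bromohydrin, the allylic ester and both alkenes.

**Compound list**
1 | 3-iodopropan-1-ol | OCCCI | starting material
2 | (3-iodopropoxy)triisopropylsilane | CC(C)[Si](C(C)C)(C(C)C)OCCCI | intermediate
3 | 2-methylcyclohex-2-en-1-one | CC1=CCCCC1=O | starting material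
4 | (S)-2-(methoxymethyl)-N-(2-methylcyclohex-2-en-1-ylidene)pyrrolidin-1-amine | CC1=CCCC/C1=N\N2CCC[C@H]2COC | intermediate
5 | lithium aza-enolate of 4 | CC1=CCCC=C1N([Li])N2CCC[C@H]2COC | intermediate
6 | (S)-2-(methoxymethyl)-N-[(6R)-2,6-dimethylcyclohex-2-en-1-ylidene]pyrrolidin-1-amine | CC1=CCC[C@@H](C)/C1=N\N2CCC[C@H]2COC | intermediate
7 | (R)-2,6-dimethylcyclohex-2-en-1-one | CC1=CCC[C@@H](C)C1=O | intermediate
8 | [3-(triisopropylsilyloxy)propyl]lithium | [Li]CCCO[Si](C(C)C)(C(C)C)C(C)C | intermediate
9 | [3-(triisopropylsilyloxy)propyl]cerium dichloride | Cl[Ce](Cl)CCCO[Si](C(C)C)(C(C)C)C(C)C | intermediate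
10 | (1R,6R)-2,6-dimethyl-1-[3-(triisopropylsilyloxy)propyl]cyclohex-2-en-1-ol | CC(C)[Si](C(C)C)(C(C)C)OCCC[C@]1(O)C(C)=CCC[C@H]1C | intermediate
11 | bromonium ion of 10, bromine anti to the chain | CC(C)[Si](C(C)C)(C(C)C)OCCC[C@]1(O)[C@@]2(C)[Br+][C@H]2CC[C@H]1C | intermediate
12 | (2S,3S,6R)-3-bromo-2,6-dimethyl-2-[3-(triisopropylsilyloxy)propyl]cyclohexan-1-one | CC(C)[Si](C(C)C)(C(C)C)OCCC[C@@]1(C)C(=O)[C@H](C)CC[C@@H]1Br | intermediate
13 | trimethylsilyl enol ether of 12 (C12=C14) | CC(C)[Si](C(C)C)(C(C)C)OCCC[C@@]1(C)C(O[Si](C)(C)C)=C(C)CC[C@@H]1Br | intermediate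
14 | (5S,6S)-5-bromo-2,6-dimethyl-6-[3-(triisopropylsilyloxy)propyl]cyclohex-2-en-1-one | CC(C)[Si](C(C)C)(C(C)C)OCCC[C@@]1(C)C(=O)C(C)=CC[C@@H]1Br | intermediate
15 | {3-[(1S,6S)-6-bromo-1,3-dimethyl-2-methylidenecyclohex-3-en-1-yl]propoxy}triisopropylsilane | CC(C)[Si](C(C)C)(C(C)C)OCCC[C@@]1(C)C(=C)C(C)=CC[C@@H]1Br | intermediate
16 | methyl 4-hydroxy-3-iodobenzoate | COC(=O)c1ccc(O)c(I)c1 | starting material
17 | methyl 3-iodo-4-(methoxymethoxy)benzoate | COCOc1ccc(cc1I)C(=O)OC | intermediate
18 | B-alkyl-9-borabicyclo[3.3.1]nonane from 15 (boron on C13, 12R) | CC(C)[Si](C(C)C)(C(C)C)OCCC[C@@]1(C)[C@H](CB2C3CCCC2CCC3)C(C)=CC[C@@H]1Br | intermediate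
19 | triisopropyl(3-Q-propoxy)silane | CC(C)[Si](C(C)C)(C(C)C)OCCC[C@@]1(C)[C@H](Cc2cc(ccc2OCOC)C(=O)OC)C(C)=CC[C@@H]1Br | intermediate
20 | 3-Q-propan-1-ol | OCCC[C@@]1(C)[C@H](Cc2cc(ccc2OCOC)C(=O)OC)C(C)=CC[C@@H]1Br | intermediate
21 | 3-Q-propanal | O=CCC[C@@]1(C)[C@H](Cc2cc(ccc2OCOC)C(=O)OC)C(C)=CC[C@@H]1Br | intermediate
22 | bromomagnesium 2-methyl-5-Q-pent-1-en-3-olate (both C8 epimers) | C=C(C)C(O[Mg]Br)CC[C@@]1(C)[C@H](Cc2cc(ccc2OCOC)C(=O)OC)C(C)=CC[C@@H]1Br | intermediate
23 | 2-methyl-5-Q-pent-1-en-3-yl acetate (both C8 epimers) | C=C(C)C(OC(C)=O)CC[C@@]1(C)[C@H](Cc2cc(ccc2OCOC)C(=O)OC)C(C)=CC[C@@H]1Br | intermediate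
24 | trimethylsilyl ketene acetal of 23 | C=C(C)C(OC(=C)O[Si](C)(C)C)CC[C@@]1(C)[C@H](Cc2cc(ccc2OCOC)C(=O)OC)C(C)=CC[C@@H]1Br | intermediate
25 | trimethylsilyl (4E)-4-methyl-7-Q-hept-4-enoate | C[Si](C)(C)OC(=O)CC/C(C)=C/CC[C@@]1(C)[C@H](Cc2cc(ccc2OCOC)C(=O)OC)C(C)=CC[C@@H]1Br | intermediate
26 | (4E)-4-methyl-7-Q-hept-4-enoic acid | OC(=O)CC/C(C)=C/CC[C@@]1(C)[C@H](Cc2cc(ccc2OCOC)C(=O)OC)C(C)=CC[C@@H]1Br | intermediate
27 | (4E)-N-methoxy-N,4-dimethyl-7-Q-hept-4-enamide | CON(C)C(=O)CC/C(C)=C/CC[C@@]1(C)[C@H](Cc2cc(ccc2OCOC)C(=O)OC)C(C)=CC[C@@H]1Br | intermediate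
28 | (6E)-2,6-dimethyl-9-Q-nona-1,6-dien-3-one | C=C(C)C(=O)CC/C(C)=C/CC[C@@]1(C)[C@H](Cc2cc(ccc2OCOC)C(=O)OC)C(C)=CC[C@@H]1Br | intermediate
29 | (3S,6E)-2,6-dimethyl-9-Q-nona-1,6-dien-3-ol | C=C(C)[C@@H](O)CC/C(C)=C/CC[C@@]1(C)[C@H](Cc2cc(ccc2OCOC)C(=O)OC)C(C)=CC[C@@H]1Br | intermediate
30 | (3S)-2-methyl-5-[(2S,3S)-2-methyl-3-(2-Q-ethyl)oxiran-2-yl]pent-1-en-3-ol | C=C(C)[C@@H](O)CC[C@]3(C)O[C@H]3CC[C@@]1(C)[C@H](Cc2cc(ccc2OCOC)C(=O)OC)C(C)=CC[C@@H]1Br | intermediate
31 | benzoic acid corresponding to 30 (seco acid) | C=C(C)[C@@H](O)CC[C@]3(C)O[C@H]3CC[C@@]1(C)[C@H](Cc2cc(ccc2OCOC)C(O)=O)C(C)=CC[C@@H]1Br | intermediate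
32 | mixed anhydride of 31 with 2-methyl-6-nitrobenzoic acid | C=C(C)[C@@H](O)CC[C@]3(C)O[C@H]3CC[C@@]1(C)[C@H](Cc2cc(ccc2OCOC)C(=O)OC(=O)c2c(C)cccc2[N+](=O)[O-])C(C)=CC[C@@H]1Br | intermediate
33 | 15-membered lactone (4S,11S,12R,17S) with (7S,8S)-epoxide, phenol methoxymethyl ether | C=C(C)[C@@H]1CC[C@]3(C)O[C@H]3CC[C@@]2(C)[C@H](Cc4cc(ccc4OCOC)C(=O)O1)C(C)=CC[C@@H]2Br | intermediate
34 | 15-membered lactone (4S,7S,8R,11S,12R,17S) bromohydrin, phenol methoxymethyl ether | C=C(C)[C@@H]1CC[C@](C)(O)[C@H](Br)CC[C@@]2(C)[C@H](Cc3cc(ccc3OCOC)C(=O)O1)C(C)=CC[C@@H]2Br | intermediate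
35 | CNP0213075.1, (4S,7S,8R,11S,12R,17S) in the numbering of the plan | C=C(C)[C@@H]1CC[C@](C)(O)[C@H](Br)CC[C@@]2(C)[C@H](Cc3cc(ccc3O)C(=O)O1)C(C)=CC[C@@H]2Br | target

**Step count and risks**
Total: 22 steps. Longest linear sequence: 20 steps (steps 2–8 and 10–22, from 2-methylcyclohex-2-en-1-one 3).

Step 6. What may go wrong: capture of the bromonium ion by the hydroxyl oxygen (bromo-epoxide formation), or bromination on the chain face, outrunning migration of the unactivated primary chain. The fallback sets out from iodide 2 and returns at enone 14.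
- Commercial 2-methylcyclohexane-1,3-dione is condensed with 1,1-dimethylhydrazine to the vinylogous hydrazide 3-(2,2-dimethylhydrazinyl)-2-methylcyclohex-2-en-1-one F1.
- KH and iodide 2 should then give, by C-alkylation, racemic 3-(dimethylhydrazono)-2-methyl-2-[3-(triisopropylsilyloxy)propyl]cyclohexan-1-one F2.
- Hydrolysis (Cu(OAc)2, aqueous THF) gives the prochiral 2-methyl-2-[3-(triisopropylsilyloxy)propyl]cyclohexane-1,3-dione F3.
- A desymmetrising CBS reduction, with the oxazaborolidine antipode chosen so that hydride arrives anti to the chain, should give (2R,3R)-3-hydroxy-2-methyl-2-[3-(triisopropylsilyloxy)propyl]cyclohexan-1-one F4.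
- Appel bromination (CBr4, PPh3) with inversion gives (2S,3S)-3-bromo-2-methyl-2-[3-(triisopropylsilyloxy)propyl]cyclohexan-1-one F5, which already carries the C11 and C17 centres of 12.
- α′-Methylation (LiN(i-Pr)2, MeI) gives the C14-epimeric 3-bromo-2,6-dimethyl ketone F6; both epimers converge on silyl enol ether 13 under the conditions of step 7 and so rejoin at 14.

Step 10. What may go wrong: poor facial selectivity in the delivery of hydrogen to C12 (the other half-chair, with chain and bromine pseudoaxial, exposes the opposite face), together with slow hydroboration of the hindered diene. The fallback sets out from enone 14 and returns at 19.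
- Dimethylsulfonium methylide (Me3S+ I−, KN(SiMe3)2, THF, −20 °C; Corey–Chaykovsky reaction) should attack the C12 carbonyl anti to the pseudoaxial C11 methyl group. A carbon nucleophile bonding to the ring carbon itself is far more sensitive to the syn-axial bromine of the other half-chair than a borane that bonds at the exocyclic carbon. This gives the spiro vinyl oxirane F7 with oxygen on the methyl face.
- Pd2(dba)3/PBu3 with HCO2H–Et3N (palladium-catalysed formate hydrogenolysis of alkenyl oxiranes) ionises the allylic C–O bond with inversion and transfers hydride to C12 from the chain face, giving the homoallylic alcohol (C13 hydroxymethyl, 12R) F8.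
- I2, PPh3 and imidazole give the primary iodide F9.
- Zinc insertion (Zn, LiCl, THF) gives the alkylzinc iodide F10, which couples with aryl iodide 17 (Pd(dppf)Cl2, Negishi coupling) to return to 19.

Step 21. What may go wrong: bromide attack at the tertiary C7, or Lewis-acid-induced rearrangement of the epoxide, instead of SN2 opening at C8. The fallback sets out from allylic alcohol 29 and returns at 34.
- The epoxidation is omitted; saponification (LiOH) gives the triene seco acid F11.
- Lactonisation (2-methyl-6-nitrobenzoic anhydride, DMAP) gives the triene 15-membered lactone F12.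
- NBS in aqueous THF at 0 °C then forms the C7=C8 bromonium ion, which water opens at the tertiary C7 (Markovnikov, anti). This fixes the constitution and the relative 7,8-configuration of 34.
- The facial choice is then left to the macrocycle, so the diastereomeric bromohydrin would have to be removed by chromatography before step 22.

**Further compounds**
F1 | step 6 | 3-(2,2-dimethylhydrazinyl)-2-methylcyclohex-2-en-1-one | CC1=C(NN(C)C)CCCC1=O
F2 | step 6 | 3-(dimethylhydrazono)-2-methyl-2-[3-(triisopropylsilyloxy)propyl]cyclohexan-1-one (racemic) | CC(C)[Si](C(C)C)(C(C)C)OCCCC1(C)C(=O)CCCC1=NN(C)C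
F3 | step 6 | 2-methyl-2-[3-(triisopropylsilyloxy)propyl]cyclohexane-1,3-dione | CC(C)[Si](C(C)C)(C(C)C)OCCCC1(C)C(=O)CCCC1=O
F4 | step 6 | (2R,3R)-3-hydroxy-2-methyl-2-[3-(triisopropylsilyloxy)propyl]cyclohexan-1-one | CC(C)[Si](C(C)C)(C(C)C)OCCC[C@@]1(C)C(=O)CCC[C@H]1O
F5 | step 6 | (2S,3S)-3-bromo-2-methyl-2-[3-(triisopropylsilyloxy)propyl]cyclohexan-1-one | CC(C)[Si](C(C)C)(C(C)C)OCCC[C@@]1(C)C(=O)CCC[C@@H]1Br
F6 | step 6 | (2S,3S)-3-bromo-2,6-dimethyl-2-[3-(triisopropylsilyloxy)propyl]cyclohexan-1-one, both C6 epimers | CC(C)[Si](C(C)C)(C(C)C)OCCC[C@@]1(C)C(=O)C(C)CC[C@@H]1Br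
F7 | step 10 | spiro vinyl oxirane at C12 of 14 (oxygen on the C11-methyl face) | CC(C)[Si](C(C)C)(C(C)C)OCCC[C@@]1(C)[C@@]2(CO2)C(C)=CC[C@@H]1Br
F8 | step 10 | {(1R,5S,6S)-5-bromo-2,6-dimethyl-6-[3-(triisopropylsilyloxy)propyl]cyclohex-2-en-1-yl}methanol | CC(C)[Si](C(C)C)(C(C)C)OCCC[C@@]1(C)[C@H](CO)C(C)=CC[C@@H]1Br
F9 | step 10 | primary iodide from F8 | CC(C)[Si](C(C)C)(C(C)C)OCCC[C@@]1(C)[C@H](CI)C(C)=CC[C@@H]1Br
F10 | step 10 | alkylzinc iodide from F9 | CC(C)[Si](C(C)C)(C(C)C)OCCC[C@@]1(C)[C@H](C[Zn]I)C(C)=CC[C@@H]1Br
F11 | step 21 | benzoic acid corresponding to 29 (triene seco acid) | C=C(C)[C@@H](O)CC/C(C)=C/CC[C@@]1(C)[C@H](Cc2cc(ccc2OCOC)C(O)=O)C(C)=CC[C@@H]1Br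
F12 | step 21 | 15-membered triene lactone, phenol methoxymethyl ether | C=C(C)[C@@H]1CC/C(C)=C/CC[C@@]2(C)[C@H](Cc3cc(ccc3OCOC)C(=O)O1)C(C)=CC[C@@H]2Br
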